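The isoflavone is cut at the C4–C4a bond of the pyranone. A (Z)-3-aryloxy-2-arylacrylic acid, which already holds O1, C2, C3, ring B and the future carbonyl carbon C4, is activated as its mixed trifluoroacetic anhydride and acylates ring A, closing the pyranone and completing the chromone in one operation. The closure exploits the fact that C4a is the only hydrogen-bearing ring-A carbon ortho to O1 and lies ortho or para to the oxygens on C5, C7 and C8a. The acid carries an isopropyl ether on O8 and an allyl ether on O5; the allyl group is later moved to C6 by Claisen rearrangement and turned into prenyl by cross-metathesis.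

Key step: step 10

Remark on numbering: chromone numbering is used throughout; ring A is the benzo ring (C4a to C8a) and ring B is the 2,4,5-trimethoxyphenyl group.
Remark on geometry (assumption): compounds 14 to 17 are drawn as Z isomers (oxygen substituent on C3 cis to the carboxyl carbon); any E isomer formed in step 8 is carried along, because both isomers should converge at the acyl cation stage of step 10.
Remark on design: the prenyl alkene is made last and under neutral conditions, because a trisubstituted alkene next to a phenol would not be expected to survive the acidic ring closure or the Lewis-acid deprotection.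

Step 1
Reactants: 1 5-bromo-2-hydroxy-3-methoxybenzaldehyde; 2 2-bromopropane
Product: 3 5-bromo-3-methoxy-2-(propan-2-yloxy)benzaldehyde
Conditions: K2CO3, DMF, 60 °C
Reagents that add atoms: 2-bromopropane, CC(C)Br
Why: Williamson etherification of the phenoxide, which is acidified by the ortho formyl group, by the secondary bromide in a dipolar aprotic solvent; the aryl bromide and the aldehyde are inert to carbonate.

Step 2
Reactants: 3 5-bromo-3-methoxy-2-(propan-2-yloxy)benzaldehyde
Product: 5 5-hydroxy-3-methoxy-2-(propan-2-yloxy)benzaldehyde, via arylboronic acid pinacol ester 4 (not isolated)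
Conditions: B2pin2, Pd(dppf)Cl2 (3 mol %), KOAc, 1,4-dioxane, 90 °C; then NaBO3·4H2O, THF/H2O, rt
Reagents that add atoms: sodium perborate (used as NaBO3·4H2O), [Na+].[O-]OB=O; bis(pinacolato)diboron, CC1(C)OB(OC1(C)C)B1OC(C)(C)C(C)(C)O1 (its boron stays only in 4)
Why: Miyaura borylation of the aryl bromide under zerovalent palladium catalysis tolerates the aldehyde, and the boronate should then be oxidised in the same flask by perborate through a 1,2-aryl shift from boron to oxygen, which is much faster than attack of this mild oxidant on the aldehyde.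

Step 3
Reactants: 5 5-hydroxy-3-methoxy-2-(propan-2-yloxy)benzaldehyde; 6 3-bromoprop-1-ene (allyl bromide)
Product: 7 3-methoxy-2-(propan-2-yloxy)-5-(prop-2-en-1-yloxy)benzaldehyde
Conditions: K2CO3, DMF, rt
Reagents that add atoms: 3-bromoprop-1-ene, C=CCBr
Why: Williamson etherification of the free phenol by a reactive allylic bromide; the allyl ether protects O5 and later supplies the three carbons that are delivered to C6.

Step 4
Reactants: 7 3-methoxy-2-(propan-2-yloxy)-5-(prop-2-en-1-yloxy)benzaldehyde
Product: 9 3-methoxy-2-(propan-2-yloxy)-5-(prop-2-en-1-yloxy)phenol, via aryl formate 8 (not isolated)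
Conditions: mCPBA (1.1 equiv), CH2Cl2, 0 °C to rt; then K2CO3 (cat.), MeOH, rt
Reagents that add atoms: 3-chloroperoxybenzoic acid, OOC(=O)c1cccc(Cl)c1
Why: Baeyer–Villiger (Dakin-type) oxidation, in which the electron-rich aryl group, pushed by the ortho isopropoxy oxygen, migrates in the Criegee adduct in preference to hydride; one equivalent of peracid should react with the aldehyde faster than with the monosubstituted allyl alkene, and the formate is removed by base-catalysed methanolysis.

Step 5
Reactants: 10 2-(2,4,5-trimethoxyphenyl)acetic acid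
Product: 11 methyl 2-(2,4,5-trimethoxyphenyl)acetate
Conditions: MeOH, H2SO4 (cat.), reflux
Reagents that add atoms: methanol, CO
Why: Fischer esterification driven by the large excess of methanol.

Step 6
Reactants: 11 methyl 2-(2,4,5-trimethoxyphenyl)acetate; 12 methyl formate
Product: 13 methyl 3-oxo-2-(2,4,5-trimethoxyphenyl)propanoate
Conditions: NaH, THF, 0 °C to rt; then 1 M HCl
Reagents that add atoms: methyl formate, COC=O
Why: crossed Claisen condensation with a non-enolisable formate, driven by formation of the stabilised sodium enolate of the formyl ester; the product is a configurationally labile aldehyde–enol tautomer mixture, so no stereochemistry is at stake.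

Step 7
Reactants: 13 methyl 3-oxo-2-(2,4,5-trimethoxyphenyl)propanoate
Product: 14 methyl (Z)-3-[(4-methylphenyl)sulfonyloxy]-2-(2,4,5-trimethoxyphenyl)prop-2-enoate
Conditions: NaH, THF, 0 °C; then TsCl, 0 °C to rt
Reagents that add atoms: 4-methylbenzenesulfonyl chloride, Cc1ccc(S(=O)(=O)Cl)cc1
Why: O-sulfonylation of the sodium enolate, which is held as a chelate between the enolate oxygen and the ester carbonyl, so that the tosyloxy group should end up cis to the ester (Z).

Step 8
Reactants: 9 3-methoxy-2-(propan-2-yloxy)-5-(prop-2-en-1-yloxy)phenol; 14 methyl (Z)-3-[(4-methylphenyl)sulfonyloxy]-2-(2,4,5-trimethoxyphenyl)prop-2-enoate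
Product: 15 methyl (Z)-3-[3-methoxy-2-(propan-2-yloxy)-5-(prop-2-en-1-yloxy)phenoxy]-2-(2,4,5-trimethoxyphenyl)prop-2-enoate
Conditions: Cs2CO3, MeCN, rt to 50 °C
Reagents that add atoms: none
Why: nucleophilic vinylic substitution by addition–elimination, in which the phenoxide adds to the carbon that bears the tosyloxy group and the short-lived ester-stabilised carbanion expels tosylate, predominantly with retention of the alkene geometry.

Step 9
Reactants: 15 methyl (Z)-3-[3-methoxy-2-(propan-2-yloxy)-5-(prop-2-en-1-yloxy)phenoxy]-2-(2,4,5-trimethoxyphenyl)prop-2-enoate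
Product: 16 (Z)-3-[3-methoxy-2-(propan-2-yloxy)-5-(prop-2-en-1-yloxy)phenoxy]-2-(2,4,5-trimethoxyphenyl)prop-2-enoic acid
Conditions: LiOH·H2O, THF/MeOH/H2O, rt; then 1 M HCl, 0 °C
Reagents that add atoms: lithium hydroxide, [Li+].[OH-]
Why: saponification by acyl–oxygen cleavage; the push–pull enol ether is a poor conjugate acceptor and becomes inert once the carboxylate is formed, and the brief cold acidification spares the enol ether.

Step 10
Reactants: 16 (Z)-3-[3-methoxy-2-(propan-2-yloxy)-5-(prop-2-en-1-yloxy)phenoxy]-2-(2,4,5-trimethoxyphenyl)prop-2-enoic acid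
Product: 18 7-methoxy-8-(propan-2-yloxy)-5-(prop-2-en-1-yloxy)-3-(2,4,5-trimethoxyphenyl)-4H-chromen-4-one, via mixed trifluoroacetic anhydride 17 (not isolated)
Conditions: (CF3CO)2O (3 equiv), CH2Cl2, 0 °C to rt
Reagents that add atoms: none
Why: Trifluoroacetic anhydride converts acid 16 into mixed anhydride 17, which reacts as an acyl cation whose alkoxyketene–oxocarbenium resonance form lowers the C2–C3 bond order, so that any E-configured material can rotate into the reactive cis arrangement before ring A attacks and a proton is lost. The closest known reaction type is the cyclodehydration of 3-aryloxyacrylic acids to chromones, an intramolecular Friedel–Crafts acylation. The one new ring, the pyranone, is closed by 6-exo attack of C4a on the acyl carbon, the carbonyl oxygen staying outside the ring. No stereocentre is formed. The step needs regioselectivity for C4a and chemoselectivity over ring B and the two ethers: C4a is the only free carbon ortho to O1 (C8 carries the isopropoxy group and C6 is out of reach of the three-atom tether), it is ortho to the O5 ether and para to the 7-methoxy group, ring B could only close a four-membered ring, and the anhydrous conditions without Lewis acid should leave the isopropyl ether, the allyl ether and its monosubstituted alkene untouched.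

Step 11
Reactants: 18 7-methoxy-8-(propan-2-yloxy)-5-(prop-2-en-1-yloxy)-3-(2,4,5-trimethoxyphenyl)-4H-chromen-4-one
Product: 20 5-hydroxy-7-methoxy-8-(propan-2-yloxy)-6-(prop-2-en-1-yl)-3-(2,4,5-trimethoxyphenyl)-4H-chromen-4-one, via 6-allyl cyclohexadienone 19 (not isolated)
Conditions: N,N-diethylaniline, 200 °C, sealed tube
Reagents that add atoms: none
Why: aromatic Claisen rearrangement, a concerted [3,3] shift that can only deliver the allyl group from O5 to C6 (the other ortho carbon, C4a, is a ring fusion), after which dienone 19 tautomerises to the phenol held by a hydrogen bond to the C4 carbonyl, which removes the transient stereocentre at C6.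

Step 12
Reactants: 20 5-hydroxy-7-methoxy-8-(propan-2-yloxy)-6-(prop-2-en-1-yl)-3-(2,4,5-trimethoxyphenyl)-4H-chromen-4-one
Product: 21 5,8-dihydroxy-7-methoxy-6-(prop-2-en-1-yl)-3-(2,4,5-trimethoxyphenyl)-4H-chromen-4-one
Conditions: BCl3 (1 M in CH2Cl2, 4 equiv), CH2Cl2, −78 to 0 °C; H2O work-up under argon
Reagents that add atoms: none
Why: Lewis-acid ether cleavage in which BCl3 binds the O8 ether oxygen and chloride removes the secondary isopropyl group, much faster than any methyl group at or below 0 °C; O5 is held meanwhile as a chelated borate and the terminal alkene should be inert.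

Step 13
Reactants: 21 5,8-dihydroxy-7-methoxy-6-(prop-2-en-1-yl)-3-(2,4,5-trimethoxyphenyl)-4H-chromen-4-one; 22 2-methylbut-2-ene
Product: 23 5,8-dihydroxy-7-methoxy-6-(3-methylbut-2-en-1-yl)-3-(2,4,5-trimethoxyphenyl)-4H-chromen-4-one
Conditions: second-generation Grubbs catalyst RuCl2(=CHPh)(PCy3)(H2IMes) (5 mol %), 2-methylbut-2-ene (large excess), CH2Cl2, 40 °C, argon
Reagents that add atoms: 2-methylbut-2-ene, CC=C(C)C
Why: olefin cross-metathesis in which the terminal methylene of the allyl group is exchanged for the isopropylidene unit of the excess trisubstituted alkene, driven by loss of propene; the new alkene has two identical methyl groups, so no geometry is at stake, and the neutral conditions spare the hydroquinone and the prenyl group.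

Compound list
1 | 5-bromo-2-hydroxy-3-methoxybenzaldehyde | COc1cc(Br)cc(C=O)c1O | starting material
2 | 2-bromopropane | CC(C)Br | starting material
3 | 5-bromo-3-methoxy-2-(propan-2-yloxy)benzaldehyde | COc1cc(Br)cc(C=O)c1OC(C)C | intermediate
4 | 3-methoxy-2-(propan-2-yloxy)-5-(4,4,5,5-tetramethyl-1,3,2-dioxaborolan-2-yl)benzaldehyde (not isolated) | COc1cc(B2OC(C)(C)C(C)(C)O2)cc(C=O)c1OC(C)C | intermediate
5 | 5-hydroxy-3-methoxy-2-(propan-2-yloxy)benzaldehyde | COc1cc(O)cc(C=O)c1OC(C)C | intermediate
6 | 3-bromoprop-1-ene (allyl bromide) | C=CCBr | starting material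
7 | 3-methoxy-2-(propan-2-yloxy)-5-(prop-2-en-1-yloxy)benzaldehyde | COc1cc(OCC=C)cc(C=O)c1OC(C)C | intermediate
8 | 3-methoxy-2-(propan-2-yloxy)-5-(prop-2-en-1-yloxy)phenyl formate (not isolated) | COc1cc(OCC=C)cc(OC=O)c1OC(C)C | intermediate
9 | 3-methoxy-2-(propan-2-yloxy)-5-(prop-2-en-1-yloxy)phenol | COc1cc(OCC=C)cc(O)c1OC(C)C | intermediate
10 | 2-(2,4,5-trimethoxyphenyl)acetic acid | COc1cc(OC)c(CC(=O)O)cc1OC | starting material
11 | methyl 2-(2,4,5-trimethoxyphenyl)acetate | COC(=O)Cc1cc(OC)c(OC)cc1OC | intermediate
12 | methyl formate | COC=O | starting material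
13 | methyl 3-oxo-2-(2,4,5-trimethoxyphenyl)propanoate (racemic and labile, in equilibrium with its hydroxymethylene enol) | COC(=O)C(C=O)c1cc(OC)c(OC)cc1OC | intermediate
14 | methyl (Z)-3-[(4-methylphenyl)sulfonyloxy]-2-(2,4,5-trimethoxyphenyl)prop-2-enoate | COC(=O)/C(c1cc(OC)c(OC)cc1OC)=C\OS(=O)(=O)c1ccc(C)cc1 | intermediate
15 | methyl (Z)-3-[3-methoxy-2-(propan-2-yloxy)-5-(prop-2-en-1-yloxy)phenoxy]-2-(2,4,5-trimethoxyphenyl)prop-2-enoate | COC(=O)/C(c1cc(OC)c(OC)cc1OC)=C\Oc1cc(OCC=C)cc(OC)c1OC(C)C | intermediate
16 | (Z)-3-[3-methoxy-2-(propan-2-yloxy)-5-(prop-2-en-1-yloxy)phenoxy]-2-(2,4,5-trimethoxyphenyl)prop-2-enoic acid | O=C(O)/C(c1cc(OC)c(OC)cc1OC)=C\Oc1cc(OCC=C)cc(OC)c1OC(C)C | intermediate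
17 | mixed anhydride of acid 16 with trifluoroacetic acid, Z (not isolated) | O=C(OC(=O)C(F)(F)F)/C(c1cc(OC)c(OC)cc1OC)=C\Oc1cc(OCC=C)cc(OC)c1OC(C)C | intermediate
18 | 7-methoxy-8-(propan-2-yloxy)-5-(prop-2-en-1-yloxy)-3-(2,4,5-trimethoxyphenyl)-4H-chromen-4-one | COc1cc(OC)c(-c2coc3c(OC(C)C)c(OC)cc(OCC=C)c3c2=O)cc1OC | intermediate
19 | 7-methoxy-8-(propan-2-yloxy)-6-(prop-2-en-1-yl)-3-(2,4,5-trimethoxyphenyl)-6H-chromene-4,5-dione (racemic at C6, not isolated) | COc1cc(OC)c(C2=COC3=C(C2=O)C(=O)C(CC=C)C(OC)=C3OC(C)C)cc1OC | intermediate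
20 | 5-hydroxy-7-methoxy-8-(propan-2-yloxy)-6-(prop-2-en-1-yl)-3-(2,4,5-trimethoxyphenyl)-4H-chromen-4-one | COc1cc(OC)c(-c2coc3c(OC(C)C)c(OC)c(CC=C)c(O)c3c2=O)cc1OC | intermediate
21 | 5,8-dihydroxy-7-methoxy-6-(prop-2-en-1-yl)-3-(2,4,5-trimethoxyphenyl)-4H-chromen-4-one | COc1cc(OC)c(-c2coc3c(O)c(OC)c(CC=C)c(O)c3c2=O)cc1OC | intermediate
22 | 2-methylbut-2-ene | CC=C(C)C | starting material
23 | 5,8-dihydroxy-7-methoxy-6-(3-methylbut-2-en-1-yl)-3-(2,4,5-trimethoxyphenyl)-4H-chromen-4-one (no stereocentres) | COc1cc(OC)c(-c2coc3c(O)c(OC)c(CC=C(C)C)c(O)c3c2=O)cc1OC | target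

Total step count: 13 steps.
Longest linear sequence: 10 steps (steps 1, 2, 3, 4, 8, 9, 10, 11, 12, 13, from compound 1 to compound 23); the ring-B branch (steps 5 to 7) joins at step 8.

Steps most likely to fail

Step 10. The mixed anhydride may be too weak an electrophile for a ring whose O1 lone pair is shared with the acrylate, the E isomer may fail to reach the cis arrangement, or the enol ether may be cleaved by acid before the ring closes. The fallback sets out from phenol 9 and acid 10 and returns at chromone 18. It makes the C4–C4a bond first and between the two fragments. Phenol 9 is acylated ortho to its hydroxyl group by acid 10 in BF3·OEt2 at 50 to 60 °C, where the boron chelate of the product directs the acyl group to the only free ortho carbon, to give the 2-hydroxydeoxybenzoin F1. F1 is then heated with N,N-dimethylformamide dimethyl acetal in toluene; the enaminone F2 that forms is closed by attack of the phenol oxygen with loss of dimethylamine, which gives 18.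

Step 13. Ruthenium hydride species formed during the reaction may move the allyl double bond into conjugation with ring A, or the free hydroquinone may be oxidised or may bind and deactivate the catalyst. The fallback sets out from 20 and returns at target 23. It builds the trisubstituted alkene by carbonyl olefination instead of metathesis. Lemieux–Johnson cleavage of the allyl group of 20 (OsO4 cat., NaIO4, 2,6-lutidine, dioxane/H2O) gives the arylacetaldehyde F3, which may rest as its lactol on O5. Wittig reaction with isopropylidenetriphenylphosphorane (excess, THF, −78 to 0 °C) gives the prenylated phenol F4. BCl3 at −78 °C with a cold quench then removes the isopropyl group to give 23.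

Step 12. The Lewis acid may also remove the 7-methyl group next to the newly formed borate, or the hydrogen chloride set free may add to the allyl group or close it onto O5. The fallback sets out from 20 and returns at hydroquinone 21. It uses oxidative dealkylation: 20 is a para-alkoxyphenol and should be oxidised by PhI(OCOCF3)2 in MeCN/H2O at 0 °C to the 5,8-quinone F5 with loss of propan-2-ol. F5 is then reduced with aqueous Na2S2O4 under argon to 21.

Further compounds
F1 | step 10 | 1-[2-hydroxy-4-methoxy-3-(propan-2-yloxy)-6-(prop-2-en-1-yloxy)phenyl]-2-(2,4,5-trimethoxyphenyl)ethan-1-one | COc1cc(OCC=C)c(C(=O)Cc2cc(OC)c(OC)cc2OC)c(O)c1OC(C)C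
F2 | step 10 | (E)-3-(dimethylamino)-1-[2-hydroxy-4-methoxy-3-(propan-2-yloxy)-6-(prop-2-en-1-yloxy)phenyl]-2-(2,4,5-trimethoxyphenyl)prop-2-en-1-one | COc1cc(OCC=C)c(C(=O)/C(c2cc(OC)c(OC)cc2OC)=C/N(C)C)c(O)c1OC(C)C
F3 | step 13 | 2-[5-hydroxy-7-methoxy-4-oxo-8-(propan-2-yloxy)-3-(2,4,5-trimethoxyphenyl)-4H-chromen-6-yl]acetaldehyde | COc1cc(OC)c(-c2coc3c(OC(C)C)c(OC)c(CC=O)c(O)c3c2=O)cc1OC
F4 | step 13 | 5-hydroxy-7-methoxy-6-(3-methylbut-2-en-1-yl)-8-(propan-2-yloxy)-3-(2,4,5-trimethoxyphenyl)-4H-chromen-4-one | COc1cc(OC)c(-c2coc3c(OC(C)C)c(OC)c(CC=C(C)C)c(O)c3c2=O)cc1OC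
F5 | step 12 | 7-methoxy-6-(prop-2-en-1-yl)-3-(2,4,5-trimethoxyphenyl)-4H-chromene-4,5,8-trione | COc1cc(OC)c(C2=COC3=C(C2=O)C(=O)C(CC=C)=C(OC)C3=O)cc1OC
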